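Ring labels: A = methoxy ring, B = para-linked ring, C = phenol ring, D = meta-linked ring. The target has no stereocentre, and the alkene geometries made on the way are erased by hydrogenation.
Enabling feature: the oxygen joining ring A C3 (ortho to the methoxy-bearing C4) to the ring B ipso carbon (para to its CH2CH2 chain) is what remains of a guaiacol-type aryl 4-alkylbenzoate once its carbonyl carbon is deleted.
Retrosynthetic cuts: (1) C=O re-inserted into the O–C(ring B) bond, taking the 19-membered ring to a 20-membered lactone; (2) the lactone acyl–O bond; (3) the ring C carbon–O(ring D) ether bond; (4) both CH2–CH2 bridges as C=C.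
Forward order: A + D by Wittig and B + C by Horner–Wadsworth–Emmons, the two halves joined by Ullmann coupling, one hydrogenation, saponification, Shiina closure of the 20-membered ring, nickel-catalysed CO loss to the 19-membered ring, MOM removal.
Key step: step 11

Remark (protecting groups): the ring C phenol is carried as its methoxymethyl (MOM) ether because it must pass hot carbonate, hydroxide and hot phosphate, where an aryl silyl ether would be at risk. The ring A phenol is carried as a benzyl ether so that the hydrogenation frees it.
Remark (alkene geometry): the ring A–ring D alkene is carried as an E/Z mixture and its SMILES has no descriptor. The ring B–ring C alkene is E.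
Remark (supply): O-benzylisovanillin and the ring B phosphonate are also catalogue items. Each is made here in one step off the longest sequence.

Step 1
Reactants: 1 isovanillin (3-hydroxy-4-methoxybenzaldehyde)
Product: 2 3-(benzyloxy)-4-methoxybenzaldehyde
Conditions: BnBr (1.1 equiv), K2CO3 (1.5 equiv), DMF, 60 °C
Reagents that add atoms: benzyl bromide, BrCc1ccccc1
Why: Williamson ether synthesis at the only acidic OH; the benzyl ether withstands the Wittig and Ullmann bases and is removed in the hydrogenation of step 8.

Step 2
Reactants: 3 3-hydroxybenzyl alcohol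
Product: 4 (3-hydroxybenzyl)triphenylphosphonium bromide
Conditions: PPh3·HBr (1.0 equiv), MeCN, reflux
Reagents that add atoms: triphenylphosphine hydrobromide, [Br-].c1ccc(cc1)[PH+](c1ccccc1)c1ccccc1
Why: Direct phosphonium salt formation from a benzylic alcohol (acid-promoted substitution at the benzylic carbon), which leaves the phenol free for step 7 and avoids a separate bromide.

Step 3
Reactants: 4 (3-hydroxybenzyl)triphenylphosphonium bromide; 2 3-(benzyloxy)-4-methoxybenzaldehyde
Product: 6 3-[2-(3-benzyloxy-4-methoxyphenyl)ethenyl]phenol (ring A–ring D stilbene; E/Z mixture), via potassium phenoxide ylide 5 (not isolated)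
Conditions: KOt-Bu (2.1 equiv), THF, 0 °C; then 2, 0 °C to rt; 1 M HCl quench
Reagents that add atoms: none
Why: Wittig olefination in which the second equivalent of base only deprotonates the meta phenol, which is not conjugated to the ylide carbon; the semistabilised ylide should give both alkene isomers, which is harmless because step 8 saturates the bond.

Step 4
Reactants: 7 3-bromo-4-hydroxybenzaldehyde
Product: 8 3-bromo-4-(methoxymethoxy)benzaldehyde
Conditions: MOMCl (1.3 equiv), i-Pr2NEt (1.5 equiv), CH2Cl2, 0 °C to rt
Reagents that add atoms: chloromethyl methyl ether, COCCl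
Why: O-alkylation of the acidic para-formyl phenol (acetal protection) gives a group stable to carbonate, hydride, hydroxide, hydrogenation and hot phosphate yet removable by mild acid.

Step 5
Reactants: 9 methyl 4-(bromomethyl)benzoate
Product: 10 methyl 4-[(diethoxyphosphoryl)methyl]benzoate
Conditions: P(OEt)3 (1.5 equiv), neat, 150 °C, EtBr distilled off
Reagents that add atoms: triethyl phosphite, CCOP(OCC)OCC
Why: Michaelis–Arbuzov reaction of a primary benzylic bromide, driven by loss of volatile bromoethane.

Step 6
Reactants: 10 methyl 4-[(diethoxyphosphoryl)methyl]benzoate; 8 3-bromo-4-(methoxymethoxy)benzaldehyde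
Product: 12 methyl 4-[(E)-2-[3-bromo-4-(methoxymethoxy)phenyl]ethenyl]benzoate (ring B–ring C bromostilbene), via sodium phosphonate carbanion 11 (not isolated)
Conditions: NaH (1.1 equiv), THF, 0 °C; then 8, 0 °C to rt
Reagents that add atoms: none
Why: Horner–Wadsworth–Emmons olefination of a non-enolisable aryl aldehyde with a benzylic phosphonate anion stabilised by the para ester, which should give the E-stilbene and leave aryl bromide, ester and MOM ether intact.

Step 7
Reactants: 12 ring B–ring C bromostilbene; 6 ring A–ring D stilbene phenol
Product: 13 methyl 4-[(E)-2-[3-[3-[2-(3-benzyloxy-4-methoxyphenyl)ethenyl]phenoxy]-4-(methoxymethoxy)phenyl]ethenyl]benzoate (open-chain B–C–D–A bis-stilbene)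
Conditions: CuI (10 mol%), N,N-dimethylglycine (30 mol%), Cs2CO3 (2 equiv), dioxane, 100 °C, Ar
Reagents that add atoms: none
Why: Ligand-accelerated Ullmann diaryl ether coupling, established for ortho-alkoxy aryl bromides with phenols; the only aryl halide and the only free phenol of the two halves are the reacting sites.

Step 8
Reactants: 13 open-chain bis-stilbene
Product: 14 methyl 4-[2-[3-[3-[2-(3-hydroxy-4-methoxyphenyl)ethyl]phenoxy]-4-(methoxymethoxy)phenyl]ethyl]benzoate
Conditions: H2 (1 atm), Pd/C (10 wt%), EtOAc–THF, rt
Reagents that add atoms: none
Why: Heterogeneous catalytic hydrogenation saturates both stilbene bonds and hydrogenolyses the benzyl ether in one operation, while the MOM acetal, diaryl ether and methyl ester are inert in a neutral solvent.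

Step 9
Reactants: 14 phenol methyl ester
Product: 15 4-[2-[3-[3-[2-(3-hydroxy-4-methoxyphenyl)ethyl]phenoxy]-4-(methoxymethoxy)phenyl]ethyl]benzoic acid (seco acid)
Conditions: LiOH·H2O (5 equiv), THF–MeOH–H2O, 45 °C; then 1 M HCl to pH 4, 0 °C
Reagents that add atoms: lithium hydroxide, [Li+].[OH-]
Why: Saponification of a methyl benzoate (acyl substitution by hydroxide); the MOM ether is base-stable and should survive the cold, brief acidification.

Step 10
Reactants: 15 seco acid
Product: 17 O-MOM 20-membered macrolactone (ring B carboxyl esterified by the ring A C3 oxygen), via mixed anhydride 16 (not isolated)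
Conditions: 2-methyl-6-nitrobenzoic anhydride (MNBA, 1.5 equiv), DMAP (4 equiv), CH2Cl2, rt, syringe-pump addition of 15 over 16 h, final 1 mM
Reagents that add atoms: none
Why: Shiina macrolactonisation, in which DMAP-mediated acyl transfer from the hindered mixed anhydride selects the ring B acyl group and slow addition at high dilution favours closure of the 20-membered ring by the only free hydroxyl, the ring A phenol.

Step 11
Reactants: 17 O-MOM 20-membered macrolactone
Product: 18 O-MOM 19-membered bis(bibenzyl) diether (MOM ether of the target)
Conditions: Ni(cod)2 (20 mol%), 3,4-bis(dicyclohexylphosphino)thiophene (dcypt, 40 mol%), dried K3PO4 (1.5 equiv), o-xylene (5 mM), reflux (144 °C), slow Ar sweep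
Reagents that add atoms: none
Why: Proposed new method: zerovalent nickel bound to the electron-rich chelating bis(dicyclohexylphosphine) should add oxidatively into the acyl–oxygen bond of the aryl benzoate, the ring B aryl group then shifts from the carbonyl carbon to nickel, CO dissociates and is carried off by the argon stream, and C–O reductive elimination from the divalent aryl nickel aryloxide joins the ring A oxygen to the ring B ipso carbon. The closest known reaction type is the nickel- or palladium-catalysed decarbonylative etherification of aryl azinecarboxylates with this ligand and base, which has not been extended to a plain benzoate or to a macrocycle; insertion and CO loss are established for phenyl benzoates in decarbonylative borylation and cross-coupling, so only the last elementary step is untested here. The 19-membered ring forms by contraction of the 20-membered lactone: after CO loss nickel takes the place of the carbonyl carbon in a 20-membered nickelacycle, and closure is a reductive elimination of two ligands on one metal, not an end-to-end cyclisation. The methoxy oxygen ortho to the phenoxide oxygen can form a five-membered chelate with nickel, which together with the 5 mM dilution should hold back aryloxide exchange between molecules and hence oligomeric ethers. The step needs chemoselectivity for the ester acyl–oxygen bond over the ring C–ring D diaryl ether, the aryl methyl ether and the MOM acetal, and this is secured because only the carbonyl-activated bond inserts readily and no reductant or organometallic partner is present to turn over an insertion elsewhere. No stereocentre is created.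

Step 12
Reactants: 18 MOM ether of the target
Product: 19 target CNP0132125.0
Conditions: HCl (1.25 M in MeOH), THF, 45 °C
Reagents that add atoms: none
Why: Acid-catalysed transacetalisation of the aryl MOM ether into methanol, under which the two diaryl ethers and the aryl methyl ether are inert.

Compound list
1 | isovanillin | COc1ccc(C=O)cc1O | starting material
2 | 3-(benzyloxy)-4-methoxybenzaldehyde | COc1ccc(C=O)cc1OCc1ccccc1 | intermediate
3 | 3-hydroxybenzyl alcohol | OCc1cccc(O)c1 | starting material
4 | (3-hydroxybenzyl)triphenylphosphonium bromide | [Br-].Oc1cccc(C[P+](c2ccccc2)(c2ccccc2)c2ccccc2)c1 | intermediate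
5 | potassium phenoxide ylide from 4 (not isolated) | [K+].[O-]c1cccc(C=P(c2ccccc2)(c2ccccc2)c2ccccc2)c1 | intermediate
6 | 3-[2-(3-benzyloxy-4-methoxyphenyl)ethenyl]phenol, E/Z mixture | COc1ccc(C=Cc2cccc(O)c2)cc1OCc1ccccc1 | intermediate
7 | 3-bromo-4-hydroxybenzaldehyde | O=Cc1ccc(O)c(Br)c1 | starting material
8 | 3-bromo-4-(methoxymethoxy)benzaldehyde | COCOc1ccc(C=O)cc1Br | intermediate
9 | methyl 4-(bromomethyl)benzoate | COC(=O)c1ccc(CBr)cc1 | starting material
10 | methyl 4-[(diethoxyphosphoryl)methyl]benzoate | CCOP(=O)(Cc1ccc(cc1)C(=O)OC)OCC | intermediate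
11 | sodium phosphonate carbanion from 10 (not isolated) | [Na+].CCOP(=O)([CH-]c1ccc(cc1)C(=O)OC)OCC | intermediate
12 | methyl 4-[(E)-2-[3-bromo-4-(methoxymethoxy)phenyl]ethenyl]benzoate | COCOc1ccc(/C=C/c2ccc(cc2)C(=O)OC)cc1Br | intermediate
13 | open-chain B–C–D–A bis-stilbene (ring B–ring C alkene E, ring D–ring A alkene E/Z) | COCOc1ccc(/C=C/c2ccc(cc2)C(=O)OC)cc1Oc1cccc(C=Cc2ccc(OC)c(OCc3ccccc3)c2)c1 | intermediate
14 | methyl 4-[2-[3-[3-[2-(3-hydroxy-4-methoxyphenyl)ethyl]phenoxy]-4-(methoxymethoxy)phenyl]ethyl]benzoate | COCOc1ccc(CCc2ccc(cc2)C(=O)OC)cc1Oc1cccc(CCc2ccc(OC)c(O)c2)c1 | intermediate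
15 | seco acid, 4-[2-[3-[3-[2-(3-hydroxy-4-methoxyphenyl)ethyl]phenoxy]-4-(methoxymethoxy)phenyl]ethyl]benzoic acid | COCOc1ccc(CCc2ccc(cc2)C(=O)O)cc1Oc1cccc(CCc2ccc(OC)c(O)c2)c1 | intermediate
16 | 2-methyl-6-nitrobenzoic mixed anhydride of seco acid 15 (not isolated) | COCOc1ccc(CCc2ccc(cc2)C(=O)OC(=O)c2c(C)cccc2[N+](=O)[O-])cc1Oc1cccc(CCc2ccc(OC)c(O)c2)c1 | intermediate
17 | O-MOM 20-membered aryl benzoate macrolactone | COc1ccc2cc1OC(=O)c1ccc(cc1)CCc1ccc(OCOC)c(c1)Oc1cccc(c1)CC2 | intermediate
18 | O-MOM 19-membered bis(bibenzyl) diether | COc1ccc2cc1Oc1ccc(cc1)CCc1ccc(OCOC)c(c1)Oc1cccc(c1)CC2 | intermediate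
19 | CNP0132125.0 | COc1ccc2cc1Oc1ccc(cc1)CCc1ccc(O)c(c1)Oc1cccc(c1)CC2 | target

Total step count: 12.
Longest linear sequence: 8 steps (4, 6, 7, 8, 9, 10, 11, 12). The branches through steps 1 and 3, 2 and 3, or 5 and 6 are equally long.

Steps most likely to fail

1. Step 11. Carbon–oxygen reductive elimination from divalent nickel may be too slow for an aryl group without an azine nitrogen. The aryl nickel aryloxide could then decay by protodemetalation or exchange aryloxide between metal centres to give open-chain and oligomeric ethers, and retained CO could deactivate the catalyst.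
   - The fallback sets out from 17 and uses known reactions only.
   - Nickel-catalysed decarbonylative borylation of the aryl benzoate (B2pin2, Ni(cod)2, 1,3-dicyclohexylimidazol-2-ylidene, Na2CO3, dioxane, 150 °C, aqueous work-up) intercepts the same aryl nickel species by transmetalation. It opens the ring to the ring A phenol carrying a ring B pinacol boronate F1.
   - Transesterification with methylboronic acid (0.1 M NaOH–acetone, rt, volatiles evaporated) gives the phenol boronic acid F2.
   - An intramolecular Chan–Lam–Evans coupling (Cu(OAc)2, pyridine, 4 Å MS, CH2Cl2, air, rt, slow addition to about 2 mM) forms the ring A oxygen–ring B carbon bond and comes back to the route at 18.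

2. Step 10. Intermolecular acylation may outrun ring closure, because four rigid arenes keep the chain ends apart. This would lead to cyclodimerisation and oligomerisation, and DMAP could reopen the aryl ester once formed.
   - The fallback sets out from 12, makes the ester bond intermolecularly and moves the ring closure to the ring A–ring D bridge.
   - Copper-catalysed ether coupling of 12 with commercial 3-hydroxybenzaldehyde (O=Cc1cccc(O)c1) under the conditions of step 7 gives the formyl diaryl ether ester F3.
   - LiOH saponification gives the formyl acid F4.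
   - Steglich esterification with isovanillin 1 (EDC·HCl, DMAP, CH2Cl2, rt) gives the dialdehyde aryl ester F5.
   - McMurry coupling (TiCl4, Zn, pyridine, THF, reflux, syringe-pump addition) closes the 20-membered ring as the macrocyclic bis-stilbene lactone F6.
   - Hydrogenation of both alkenes (H2, Pd/C, EtOAc, rt) comes back to the route at 17.

3. Step 7. Coupling at the bromide flanked by the MOM ether may be sluggish, so that hydrodebromination and slow ester cleavage by carbonate compete during long heating.
   - The fallback sets out from 12 and replaces the halide–phenoxide coupling with an oxidative boron–phenol coupling under near-neutral conditions.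
   - Miyaura borylation (B2pin2, Pd(dppf)Cl2, KOAc, dioxane, 90 °C) gives the ring C pinacol boronate F7.
   - Chan–Lam–Evans coupling with phenol 6 (Cu(OAc)2, pyridine, B(OH)3, 4 Å MS, MeCN, air, 60 °C) comes back to the route at 13.

Further compounds
F1 | step 11 | ring-opened ring A phenol with ring B pinacol boronate | COCOc1ccc(CCc2ccc(cc2)B2OC(C)(C)C(C)(C)O2)cc1Oc1cccc(CCc2ccc(OC)c(O)c2)c1
F2 | step 11 | ring-opened ring A phenol with ring B boronic acid | COCOc1ccc(CCc2ccc(cc2)B(O)O)cc1Oc1cccc(CCc2ccc(OC)c(O)c2)c1
F3 | step 10 | methyl 4-[(E)-2-[3-(3-formylphenoxy)-4-(methoxymethoxy)phenyl]ethenyl]benzoate | COCOc1ccc(/C=C/c2ccc(cc2)C(=O)OC)cc1Oc1cccc(C=O)c1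
F4 | step 10 | 4-[(E)-2-[3-(3-formylphenoxy)-4-(methoxymethoxy)phenyl]ethenyl]benzoic acid | COCOc1ccc(/C=C/c2ccc(cc2)C(=O)O)cc1Oc1cccc(C=O)c1
F5 | step 10 | 5-formyl-2-methoxyphenyl ester of F4 (dialdehyde) | COCOc1ccc(/C=C/c2ccc(cc2)C(=O)Oc2cc(C=O)ccc2OC)cc1Oc1cccc(C=O)c1
F6 | step 10 | 20-membered macrolactone with both bridges as alkenes (new alkene E/Z) | COc1ccc2cc1OC(=O)c1ccc(cc1)/C=C/c1ccc(OCOC)c(c1)Oc1cccc(c1)C=C2
F7 | step 7 | methyl 4-[(E)-2-[4-(methoxymethoxy)-3-(4,4,5,5-tetramethyl-1,3,2-dioxaborolan-2-yl)phenyl]ethenyl]benzoate | COCOc1ccc(/C=C/c2ccc(cc2)C(=O)OC)cc1B1OC(C)(C)C(C)(C)O1
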